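**Retrosynthetic overview**
- Only one ring is built, the cyclohexanone ring of the tetralone. It is closed last, between a vinylnaphthol and an α-bromoacetyl hydroquinone, both flat and unprotected; the naphthalene and hydroquinone rings are bought.
- Key disconnection: tetralone C2–C3 and C4–C4a. Both bonds are made together in a photoredox radical–polar crossover [4+2] annulation, and the ring closure runs under a chiral phosphoric acid and sets C4, the only stereocentre.
- Enabling feature: the free OH at C4 of the naphthalene ring is para to C1, the ring carbon that bears the stereocentre. Tetralone C4 is therefore a latent para-quinone methide carbon (flat, electrophilic, stereoconvergent). The OH at tetralone C5 is ortho to C4a, which makes C4a the nucleophile and gives the catalyst a hydrogen-bond handle. The C8–OH···O=C1 hydrogen bond folds the chain towards C4a.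
- The vinylnaphthol comes from C2h-symmetric 1,5-dimethoxynaphthalene by formylation, demethylation para to CHO and methylenation. The bromoketone comes from 2',5'-dihydroxyacetophenone.

Key step: step 5

The sense of induction of the chiral acid in step 5 cannot be derived from a close analogue. TRIP, 3,3'-bis(2,4,6-triisopropylphenyl)-1,1'-binaphthyl-2,2'-diyl hydrogen phosphate, is equally available as either enantiomer, and the one that leads to the (S) product is used.

Step 1
Reactants: 1 1,5-dimethoxynaphthalene
Product: 3 4,8-dimethoxynaphthalene-1-carbaldehyde, via [(4,8-dimethoxynaphthalen-1-yl)methylidene]dimethylammonium dichlorophosphate 2 (not isolated)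
Conditions: POCl3 (1.5 equiv), DMF (2 equiv), PhMe, 100 °C; then ice-water
Reagents that add atoms: N,N-dimethylformamide, CN(C)C=O (formyl carbon); water, O (carbonyl oxygen)
Why: Vilsmeier–Haack formylation attacks the α-position para to a methoxy group, and because the two such positions of symmetric 1 are equivalent a single aldehyde should form, while the iminium group of 2 deactivates the ring system against a second attack.

Step 2
Reactants: 3 4,8-dimethoxynaphthalene-1-carbaldehyde
Product: 4 4-hydroxy-8-methoxynaphthalene-1-carbaldehyde
Conditions: NaSEt (2.5 equiv), DMF, 100 °C; then 1 M HCl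
Reagents that add atoms: none
Why: In this nucleophilic (SN2) aryl methyl ether cleavage by thiolate only the C4 methoxy group is conjugated (para) with the formyl group and leaves as a vinylogous carboxylate, whereas the C8 oxygen has no conjugation with C1; Lewis acids, which would chelate CHO and the peri OMe and cleave the wrong ether, are avoided.

Step 3
Reactants: 4 4-hydroxy-8-methoxynaphthalene-1-carbaldehyde
Product: 5 4-ethenyl-5-methoxynaphthalen-1-ol
Conditions: Ph3PCH3Br (2.5 equiv), KOtBu (3.5 equiv), THF, 0 °C to rt; product kept cold under Ar with BHT and used at once
Reagents that add atoms: methyltriphenylphosphonium bromide, C[P+](c1ccccc1)(c1ccccc1)c1ccccc1.[Br-]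
Why: In this Wittig methylenation the excess base first takes the naphthol proton and the non-stabilised ylide then methylenates the aldehyde, as is known for unprotected 4-hydroxybenzaldehydes.

Step 4
Reactants: 6 1-(2,5-dihydroxyphenyl)ethan-1-one (2',5'-dihydroxyacetophenone)
Product: 7 2-bromo-1-(2,5-dihydroxyphenyl)ethan-1-one (2-bromo-2',5'-dihydroxyacetophenone)
Conditions: CuBr2 (2.0 equiv), EtOAc/CHCl3 1:1, reflux
Reagents that add atoms: copper(II) bromide, [Cu+2].[Br-].[Br-]
Why: Heterogeneous copper(II) bromide α-bromination of aryl methyl ketones delivers bromine to the enol carbon of hydroxyacetophenones rather than to the ring, and the hydrogen-bonded acyl group makes this hydroquinone harder to oxidise.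

Step 5
Reactants: 5 4-ethenyl-5-methoxynaphthalen-1-ol; 7 2-bromo-1-(2,5-dihydroxyphenyl)ethan-1-one (1.2 equiv)
Product: 9 (4S)-5,8-dihydroxy-4-(4-hydroxy-8-methoxynaphthalen-1-yl)-3,4-dihydronaphthalen-1(2H)-one, via (4E)-4-[4-(2,5-dihydroxyphenyl)-4-oxobutylidene]-5-methoxynaphthalen-1(4H)-one 8 (not isolated)
Conditions: fac-Ir(ppy)3 (1 mol %), TRIP (10 mol %) of the hand that gives the (4S) product, powdered Na2HPO4 (3 equiv), 4 Å MS, CH2Cl2/PhMe 1:1 (5 mM), Ar, 450 nm LEDs, −10 °C, 5 added over 8 h; then dark, rt
Reagents that add atoms: none
Why: Proposed new method: photoexcited Ir(ppy)3 cleaves the C–Br bond of 7 reductively, the electrophilic α-keto radical adds to the terminal vinyl carbon of 5 (C2–C3 bond), the electron-rich benzylic radical is oxidised by Ir(IV) or by further 7 (chain) with loss of the naphthol proton to the planar para-quinone methide 8, and the ring carbon ortho to the 5'-OH of the hydroquinone adds to its exocyclic carbon (C4–C4a bond), after which both rings rearomatise. The closest known reaction types are the radical annulation of phenacyl radical precursors with alkenes to 1-tetralones, the photoredox/chiral phosphate dicarbofunctionalisation of enamides with α-bromocarbonyl compounds and arenes, and the chiral phosphoric acid catalysed 1,6-arylation of para-quinone methides made in situ; their merger on a vinylnaphthol with a tethered acylhydroquinone as the arene is new. The only ring closed, the cyclohexanone ring, forms by a 6-exo-trig 1,6-conjugate (Friedel–Crafts type) addition with respect to the exocyclic C=C of 8. The only stereocentre, C4, is set in this closure by the catalyst, which should hold the carbonyl oxygen of 8 with its acidic OH and the 5'-OH with its P=O and so expose one face of the quinone methide, while the peri methoxy group allows only the (E) geometry of 8 and both mirror-image forms of the preceding radical converge on this one flat intermediate. Regioselectivity of the radical addition follows from benzylic stabilisation, and site selectivity of the arylation follows from the tether (only this ring carbon can reach) and from the 2'-OH···O=C hydrogen bond, which turns the chain towards it, meets much of the electron demand of the acyl group and keeps this OH from displacing bromide; attack of the ketone oxygen on 8 and loss of a proton next to its exocyclic carbon are reversible under the acid, the C–C closure is not. High dilution and slow addition of 5 should keep intermolecular capture of 8 by electron-rich alkene below the unimolecular closure, and because the sodium salt of the catalyst is the only soluble base, the proton set free by the chain should reach 8 only as the chiral acid.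

**Compound list**
1 | 1,5-dimethoxynaphthalene | COc1cccc2c(OC)cccc12 | starting material
2 | [(4,8-dimethoxynaphthalen-1-yl)methylidene]dimethylammonium dichlorophosphate | COc1ccc(C=[N+](C)C)c2c(OC)cccc12.[O-]P(=O)(Cl)Cl | intermediate
3 | 4,8-dimethoxynaphthalene-1-carbaldehyde | COc1ccc(C=O)c2c(OC)cccc12 | intermediate
4 | 4-hydroxy-8-methoxynaphthalene-1-carbaldehyde | COc1cccc2c(O)ccc(C=O)c12 | intermediate
5 | 4-ethenyl-5-methoxynaphthalen-1-ol | COc1cccc2c(O)ccc(C=C)c12 | intermediate
6 | 1-(2,5-dihydroxyphenyl)ethan-1-one | CC(=O)c1cc(O)ccc1O | starting material
7 | 2-bromo-1-(2,5-dihydroxyphenyl)ethan-1-one | O=C(CBr)c1cc(O)ccc1O | intermediate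
8 | (4E)-4-[4-(2,5-dihydroxyphenyl)-4-oxobutylidene]-5-methoxynaphthalen-1(4H)-one | COc1cccc2C(=O)C=C/C(=C\CCC(=O)c3cc(O)ccc3O)c12 | intermediate
9 | (4S)-5,8-dihydroxy-4-(4-hydroxy-8-methoxynaphthalen-1-yl)-3,4-dihydronaphthalen-1(2H)-one | COc1cccc2c(O)ccc([C@@H]3CCC(=O)c4c(O)ccc(O)c43)c12 | target

Total step count: 5. Longest linear sequence: 4 (steps 1, 2, 3, 5).

**Steps most likely to fail**

1. Step 5.
   - What may go wrong: the two catalytic cycles may interfere. Acid may oligomerise the vinylnaphthol while it waits for the radical. Electron-rich alkene may capture the quinone methide faster than the ring closes. Closure under hydrogen bromide outside the chiral pocket may erode facial selectivity.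
   - Fallback (known chemistry): the two bond formations are separated. From 5 and 7, a photoredox three-component alkoxyalkylation of the styrene type is run (fac-Ir(ppy)3, Na2HPO4, MeOH/MeCN, blue LEDs). Methanol in large excess captures the quinone methide, which should give racemic 1-(2,5-dihydroxyphenyl)-4-(4-hydroxy-8-methoxynaphthalen-1-yl)-4-methoxybutan-1-one F1. F1 is purified free of halide and of 5. It is then ionised by the appropriate TRIP enantiomer alone (PhMe, 5 Å MS, high dilution) in the known stereoconvergent arylation of para-quinone methides generated from para-hydroxybenzyl ethers. This comes back to the route at 9.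

2. Step 4.
   - What may go wrong: copper(II) may oxidise the hydroquinone, or bromine may enter the electron-rich ring.
   - Fallback: from 6, exhaustive silylation (TMSOTf, Et3N, CH2Cl2, 0 °C) should give trimethyl({1-[2,5-bis(trimethylsilyloxy)phenyl]ethenyl}oxy)silane F2. NBS (THF, −78 °C) brominates only the enol ether carbon and should give 2-bromo-1-[2,5-bis(trimethylsilyloxy)phenyl]ethan-1-one F3. Brief methanolysis (MeOH, cat. citric acid) frees both phenols and comes back to the route at 7.

3. Step 3.
   - What may go wrong: methylenation of the aldehyde may be sluggish, because it is deactivated as its naphtholate and hindered by the peri methoxy group.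
   - Fallback: from 4, Knoevenagel–Doebner condensation with malonic acid (pyridine, cat. piperidine, 80 °C) should give (E)-3-(4-hydroxy-8-methoxynaphthalen-1-yl)prop-2-enoic acid F4. Its base-promoted thermal decarboxylation (Et3N, DMF, 110 °C, BHT) runs through the quinone methide tautomer and therefore draws on the para OH. This comes back to the route at 5.

**Further compounds**
F1 | step 5 | rac-1-(2,5-dihydroxyphenyl)-4-(4-hydroxy-8-methoxynaphthalen-1-yl)-4-methoxybutan-1-one | COC(CCC(=O)c1cc(O)ccc1O)c1ccc(O)c2cccc(OC)c12
F2 | step 4 | trimethyl({1-[2,5-bis(trimethylsilyloxy)phenyl]ethenyl}oxy)silane | C=C(O[Si](C)(C)C)c1cc(O[Si](C)(C)C)ccc1O[Si](C)(C)C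
F3 | step 4 | 2-bromo-1-[2,5-bis(trimethylsilyloxy)phenyl]ethan-1-one | O=C(CBr)c1cc(O[Si](C)(C)C)ccc1O[Si](C)(C)C
F4 | step 3 | (E)-3-(4-hydroxy-8-methoxynaphthalen-1-yl)prop-2-enoic acid | COc1cccc2c(O)ccc(/C=C/C(=O)O)c12
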